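**Plan**
Retrosynthesis: the cinnamoyl C1'–C(=O) bond is cut first (back to a phenol-directed formylation). Ring A' is then opened across C2'–C3' and C4'–C5' to a 4-(methoxyethynyl)flavan and a 3-alkoxycyclobutenone. The C4–C(sp) bond, the C2–phenyl bond and the pyranone ring are cut last, back to 5-methoxyresorcinol.
Enabling feature: ring A' (C1' = acyl carbon) has oxygen on C2', C4' and C6', and C3', the carbon bonded to flavan C4, lies between the C2' hydroxyl and the C4' methoxyl. A cyclobutenone (C1', C2', C5', C6') and a methoxyalkyne (C3', C4') assemble exactly this pattern.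
Forward: ring A is oxygenated by two directed metalations, the pyranone ring is closed, phenyl is added at C2, the alkyne is set at C4, ring A' is built by benzannulation, and the cinnamoyl chain is joined at C1'.
Stereochemistry: C2 (R) comes from ligand-controlled palladium-catalysed conjugate addition of phenylboronic acid. C4 (R, trans to phenyl) comes from substrate-controlled capture of the flavan-4-yl cation. Both centres are then carried through neutral or low-temperature steps.

Key step: step 12

Remark: cyclobutane-1,3-dione is taken as a purchasable building block, and the oxygen destined for C6' is carried as a benzyl ether so that it leaves together with the 7-O-benzyl group at −78 °C.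

Step 1
Reactants: 1 5-methoxyresorcinol
Product: 2 1-methoxy-3,5-bis(methoxymethoxy)benzene
Conditions: NaH (2.4 equiv), MOMCl (2.3 equiv), DMF, 0 °C to rt
Reagents that add atoms: chloromethyl methyl ether, COCCl
Why: Williamson-type O-alkylation of the bis-phenoxide installs two equivalent methoxymethyl ethers that later direct ring metalation.

Step 2
Reactants: 2 1-methoxy-3,5-bis(methoxymethoxy)benzene
Product: 5 4-methoxy-2,6-bis(methoxymethoxy)phenol, via aryllithium 3 (not isolated), via arylboronate 4 (not isolated)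
Conditions: n-BuLi (1.2 equiv), THF, 0 °C to rt; B(OMe)3, −78 °C to rt; AcOH, 30% aq. H2O2, 0 °C to rt
Reagents that add atoms: hydrogen peroxide, OO
Why: Directed ortho-metalation should occur at the ring carbon flanked by both chelating OMOM groups, and borate trapping followed by peroxide oxidation (borylation–oxidation) turns that C–Li bond into the phenol that becomes the C8 oxygen.

Step 3
Reactants: 5 4-methoxy-2,6-bis(methoxymethoxy)phenol
Product: 6 2,5-dimethoxy-1,3-bis(methoxymethoxy)benzene
Conditions: MeI (1.5 equiv), K2CO3, acetone, reflux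
Reagents that add atoms: iodomethane, CI
Why: Williamson methylation of the phenoxide fixes the future 8-methoxy group.

Step 4
Reactants: 6 2,5-dimethoxy-1,3-bis(methoxymethoxy)benzene
Product: 8 1-[3,6-dimethoxy-2,4-bis(methoxymethoxy)phenyl]ethan-1-one, via aryllithium 7 (not isolated)
Conditions: n-BuLi (1.2 equiv), TMEDA, THF, 0 °C; MeC(O)N(OMe)Me, −78 to 0 °C; H2O
Reagents that add atoms: N-methoxy-N-methylacetamide, CC(=O)N(C)OC
Why: A second directed ortho-metalation at one of the two equivalent remaining ring positions (between OMOM and OMe) and Weinreb ketone synthesis should give the acetophenone, over-addition being blocked by the chelated tetrahedral adduct.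

Step 5
Reactants: 8 1-[3,6-dimethoxy-2,4-bis(methoxymethoxy)phenyl]ethan-1-one
Product: 10 7-hydroxy-5,8-dimethoxy-4H-chromen-4-one, via enaminone 9 (not isolated)
Conditions: Me2NCH(OMe)2 (neat), 110 °C; evaporate; conc. HCl, MeOH, 60 °C
Reagents that add atoms: N,N-dimethylformamide dimethyl acetal, COC(OC)N(C)C
Why: Condensation of the methyl ketone with the amide acetal gives the enaminone, and acid then cleaves both MOM acetals so that the ortho phenol closes the pyranone by conjugate addition–elimination of dimethylamine (enaminone chromone synthesis), the para phenol being unable to reach the chain.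

Step 6
Reactants: 10 7-hydroxy-5,8-dimethoxy-4H-chromen-4-one
Product: 11 7-(benzyloxy)-5,8-dimethoxy-4H-chromen-4-one
Conditions: BnBr, K2CO3, DMF, rt to 50 °C
Reagents that add atoms: benzyl bromide, BrCc1ccccc1
Why: Williamson benzylation of the only free phenol masks O7 with a group that should survive every later step and leave without reduction at the end.

Step 7
Reactants: 11 7-(benzyloxy)-5,8-dimethoxy-4H-chromen-4-one; 12 phenylboronic acid
Product: 13 (2R)-7-(benzyloxy)-5,8-dimethoxy-2-phenylchroman-4-one
Conditions: Pd(OCOCF3)2 (10 mol %), (S)-t-BuPyOx (12 mol %), NH4PF6 (30 mol %), H2O (5 equiv), ClCH2CH2Cl, 60 °C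
Reagents that add atoms: none
Why: Asymmetric conjugate addition of an arylboronic acid to a chromone under divalent palladium proceeds by transmetalation, face-selective insertion of C2=C3 into the aryl–palladium bond under control of the pyridine–oxazoline ligand (setting C2 as R) and protonolysis of the palladium enolate by water; the ligand antipode is at hand should the sense of induction differ from that of the carbocyclic enone series.

Step 8
Reactants: 13 (2R)-7-(benzyloxy)-5,8-dimethoxy-2-phenylchroman-4-one
Product: 14 (2R,4R)-7-(benzyloxy)-5,8-dimethoxy-2-phenylchroman-4-ol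
Conditions: NaBH4, MeOH/THF, 0 °C to rt
Reagents that add atoms: none
Why: Borohydride reduction of the flavanone is expected to give mainly the 2,4-cis alcohol (new centre 4R, by axial hydride delivery to the half-chair with equatorial phenyl), and the configuration of this centre is of no consequence because it is erased by ionisation in step 10.

Step 9
Reactants: 15 chloroacetaldehyde dimethyl acetal
Product: 17 tributyl(methoxyethynyl)stannane, via sodium methoxyacetylide 16 (not isolated)
Conditions: NaNH2 (3.1 equiv), liq. NH3, −33 °C; NH3 evaporated, THF; Bu3SnCl, −78 °C to rt; filtration, distillation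
Reagents that add atoms: tributyltin chloride, CCCC[Sn](Cl)(CCCC)CCCC
Why: Two successive amide-induced eliminations (methanol, then hydrogen chloride) and deprotonation convert the chloroacetal into the alkoxyacetylide, which is stannylated at carbon by substitution at tin.

Step 10
Reactants: 14 (2R,4R)-7-(benzyloxy)-5,8-dimethoxy-2-phenylchroman-4-ol; 17 tributyl(methoxyethynyl)stannane
Product: 18 (2R,4R)-7-(benzyloxy)-5,8-dimethoxy-4-(methoxyethynyl)-2-phenylchromane
Conditions: 17 (2 equiv), BF3·OEt2 (20 mol %), 4 Å MS, CH2Cl2, −78 to −40 °C; Et3N quench; Et3N-deactivated silica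
Reagents that add atoms: none
Why: Lewis-acid ionisation of the benzylic alcohol gives a flavan-4-yl cation stabilised by O1, 5-OMe and 7-OBn, which is captured in an SN1 alkynylation by ipso attack of the tin-bearing carbon of the ynol ether (the carbon beta to oxygen) with loss of Bu3Sn+, the slim nucleophile entering pseudo-axially on the half-chair face opposite the equatorial C2 phenyl so that the 2,4-trans (4R) centre is set by the substrate.

Step 11
Reactants: 19 cyclobutane-1,3-dione
Product: 20 3-(benzyloxy)cyclobut-2-en-1-one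
Conditions: BnOH, PPh3, DIAD, THF, 0 °C to rt
Reagents that add atoms: benzyl alcohol, OCc1ccccc1
Why: The strongly acidic enol of the 1,3-dione is O-alkylated under Mitsunobu conditions, the usual way from cyclic 1,3-diones to their vinylogous esters.

Step 12
Reactants: 18 (2R,4R)-7-(benzyloxy)-5,8-dimethoxy-4-(methoxyethynyl)-2-phenylchromane; 20 3-(benzyloxy)cyclobut-2-en-1-one
Product: 25 5-(benzyloxy)-2-[(2R,4R)-7-(benzyloxy)-5,8-dimethoxy-2-phenylchroman-4-yl]-3-methoxyphenol, via vinylketene 21 (not isolated), via vinylcyclobutenone 22 (not isolated), via dienylketene 23 (not isolated), via cyclohexadienone 24 (not isolated)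
Conditions: 20 (1.5 equiv, in portions), toluene, 80 °C then 110 °C, argon; then K2CO3, MeOH, rt
Reagents that add atoms: none
Why: Heating opens 20 by 4π electrocyclic ring opening to vinylketene 21, whose ketene unit adds to ynol ether 18 in a [2+2] cycloaddition (forming C2'–C3' and C4'–C5') to give vinylcyclobutenone 22; a second 4π opening gives dienylketene 23, which closes ring A' by thermal disrotatory 6π electrocyclisation between the former carbonyl carbon (C2') and the methylene carbon (C1') to cyclohexadienone 24 and tautomerises to phenol 25. The closest known reaction is the Danheiser benzannulation of cyclobutenones with alkoxy- and siloxyalkynes. No stereocentre is created, and because every event is neutral and pericyclic the C2 and C4 centres of the flavan should not be touched. The selectivity needed is the regiochemistry of the ketene–alkyne cycloaddition, and the polarised ynol ether secures it: its nucleophilic carbon, the one carrying the flavanyl group, bonds to the electrophilic ketene carbonyl carbon, which places the new hydroxyl (C2') and the methoxyl (C4') on either side of C3' and the benzyloxy group para to it (C6'). The methyl ynol ether has no beta-hydrogen on its O-alkyl group and so cannot fragment by the retro-ene path open to higher alkoxyalkynes, and the brief carbonate methanolysis returns any phenol acylated by excess ketene.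

Step 13
Reactants: 25 5-(benzyloxy)-2-[(2R,4R)-7-(benzyloxy)-5,8-dimethoxy-2-phenylchroman-4-yl]-3-methoxyphenol
Product: 26 6-(benzyloxy)-3-[(2R,4R)-7-(benzyloxy)-5,8-dimethoxy-2-phenylchroman-4-yl]-2-hydroxy-4-methoxybenzaldehyde
Conditions: MgCl2 (anhydrous), Et3N, (CH2O)n, MeCN, reflux; cold 1 M HCl work-up
Reagents that add atoms: paraformaldehyde (formaldehyde), C=O
Why: Magnesium phenoxide-directed ortho-formylation (Casnati–Skattebøl reaction) delivers formaldehyde only ortho to the free hydroxyl, and since C3' is substituted the single site left is C1', the hydroxymethyl adduct being oxidised in the flask by a second formaldehyde through hydride transfer.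

Step 14
Reactants: 26 6-(benzyloxy)-3-[(2R,4R)-7-(benzyloxy)-5,8-dimethoxy-2-phenylchroman-4-yl]-2-hydroxy-4-methoxybenzaldehyde
Product: 27 (E)-1-{6-(benzyloxy)-3-[(2R,4R)-7-(benzyloxy)-5,8-dimethoxy-2-phenylchroman-4-yl]-2-hydroxy-4-methoxyphenyl}-3-phenylprop-2-en-1-ol (both epimers at the carbinol carbon)
Conditions: (E)-PhCH=CHMgBr (3 equiv), THF, −78 to 0 °C; pH 7 buffer, 0 °C; crude used at once
Reagents that add atoms: (E)-styrylmagnesium bromide, Br[Mg]/C=C/c1ccccc1
Why: Grignard 1,2-addition to the aldehyde (one equivalent being spent on the phenol) gives the allylic carbinol as a mixture of epimers at the new centre, which is left uncontrolled because it is oxidised away in step 15, and the product is not stored because an ortho-hydroxybenzylic alcohol can ionise to an ortho-quinone methide.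

Step 15
Reactants: 27 the epimeric allylic carbinols
Product: 28 (E)-1-{6-(benzyloxy)-3-[(2R,4R)-7-(benzyloxy)-5,8-dimethoxy-2-phenylchroman-4-yl]-2-hydroxy-4-methoxyphenyl}-3-phenylprop-2-en-1-one
Conditions: activated MnO2 (20 equiv), CH2Cl2, rt
Reagents that add atoms: none
Why: MnO2 oxidation of the doubly activated (allylic and benzylic) alcohol should give the enone under neutral conditions, and any Z-enone from a Z-contaminated Grignard reagent is expected to relax to the conjugated, hydrogen-bonded E-chalcone.

Step 16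
Reactants: 28 the chalcone dibenzyl ether
Product: 29 target
Conditions: BCl3 (1 M in CH2Cl2, 6 equiv), C6HMe5 (8 equiv), CH2Cl2, −78 °C; MeOH/CHCl3 quench at −78 °C; aq. NaHCO3
Reagents that add atoms: none
Why: Boron trichloride with pentamethylbenzene as a non-basic benzyl-cation scavenger should cleave both aryl benzyl ethers at −78 °C (the 6'-ether with chelation assistance from the ketone), a non-reductive debenzylation that is expected to spare the enone, the aryl methyl ethers and the C2 and C4 centres.

**Compound list**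
In 22–24, "flavan-4-yl" is the (2R)-7-(benzyloxy)-5,8-dimethoxy-2-phenylchroman-4-yl unit of 18 with its 2,4-trans geometry.

1 | 5-methoxyresorcinol (5-methoxybenzene-1,3-diol) | COc1cc(O)cc(O)c1 | starting material
2 | 1-methoxy-3,5-bis(methoxymethoxy)benzene | COCOc1cc(OC)cc(OCOC)c1 | intermediate
3 | [4-methoxy-2,6-bis(methoxymethoxy)phenyl]lithium | [Li]c1c(OCOC)cc(OC)cc1OCOC | intermediate (not isolated)
4 | dimethyl [4-methoxy-2,6-bis(methoxymethoxy)phenyl]boronate | COB(OC)c1c(OCOC)cc(OC)cc1OCOC | intermediate (not isolated)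
5 | 4-methoxy-2,6-bis(methoxymethoxy)phenol | COCOc1cc(OC)cc(OCOC)c1O | intermediate
6 | 2,5-dimethoxy-1,3-bis(methoxymethoxy)benzene | COCOc1cc(OC)cc(OCOC)c1OC | intermediate
7 | [3,6-dimethoxy-2,4-bis(methoxymethoxy)phenyl]lithium | [Li]c1c(OCOC)c(OC)c(OCOC)cc1OC | intermediate (not isolated)
8 | 1-[3,6-dimethoxy-2,4-bis(methoxymethoxy)phenyl]ethan-1-one | CC(=O)c1c(OCOC)c(OC)c(OCOC)cc1OC | intermediate
9 | (E)-3-(dimethylamino)-1-[3,6-dimethoxy-2,4-bis(methoxymethoxy)phenyl]prop-2-en-1-one | CN(C)/C=C/C(=O)c1c(OCOC)c(OC)c(OCOC)cc1OC | intermediate (not isolated)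
10 | 7-hydroxy-5,8-dimethoxy-4H-chromen-4-one | O=c1ccoc2c(OC)c(O)cc(OC)c12 | intermediate
11 | 7-(benzyloxy)-5,8-dimethoxy-4H-chromen-4-one | O=c1ccoc2c(OC)c(OCc3ccccc3)cc(OC)c12 | intermediate
12 | phenylboronic acid | OB(O)c1ccccc1 | starting material
13 | (2R)-7-(benzyloxy)-5,8-dimethoxy-2-phenylchroman-4-one | O=C1C[C@H](c2ccccc2)Oc2c(OC)c(OCc3ccccc3)cc(OC)c21 | intermediate
14 | (2R,4R)-7-(benzyloxy)-5,8-dimethoxy-2-phenylchroman-4-ol (2,4-cis) | O[C@@H]1C[C@H](c2ccccc2)Oc2c(OC)c(OCc3ccccc3)cc(OC)c21 | intermediate
15 | chloroacetaldehyde dimethyl acetal (2-chloro-1,1-dimethoxyethane) | COC(CCl)OC | starting material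
16 | sodium methoxyacetylide | COC#C[Na] | intermediate (not isolated)
17 | tributyl(methoxyethynyl)stannane | CCCC[Sn](CCCC)(CCCC)C#COC | intermediate
18 | (2R,4R)-7-(benzyloxy)-5,8-dimethoxy-4-(methoxyethynyl)-2-phenylchromane (2,4-trans) | COC#C[C@H]1C[C@H](c2ccccc2)Oc2c(OC)c(OCc3ccccc3)cc(OC)c21 | intermediate
19 | cyclobutane-1,3-dione | O=C1CC(=O)C1 | starting material
20 | 3-(benzyloxy)cyclobut-2-en-1-one | O=C1CC(OCc2ccccc2)=C1 | intermediate
21 | 3-(benzyloxy)buta-1,3-dien-1-one (vinylketene) | C=C(OCc1ccccc1)C=C=O | intermediate (not isolated)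
22 | 4-[1-(benzyloxy)ethenyl]-2-(flavan-4-yl)-3-methoxycyclobut-2-en-1-one (vinylcyclobutenone; both epimers at the ring sp3 carbon) | O=C1C([C@H]2C[C@H](c3ccccc3)Oc3c(OC)c(OCc4ccccc4)cc(OC)c32)=C(OC)C1C(=C)OCc1ccccc1 | intermediate (not isolated)
23 | (3E)-5-(benzyloxy)-2-(flavan-4-yl)-3-methoxyhexa-1,3,5-trien-1-one (dienylketene) | O=C=C([C@H]1C[C@H](c2ccccc2)Oc2c(OC)c(OCc3ccccc3)cc(OC)c21)/C(OC)=C\C(=C)OCc1ccccc1 | intermediate (not isolated)
24 | 5-(benzyloxy)-2-(flavan-4-yl)-3-methoxycyclohexa-2,4-dien-1-one | O=C1CC(OCc2ccccc2)=CC(OC)=C1[C@H]1C[C@H](c2ccccc2)Oc2c(OC)c(OCc3ccccc3)cc(OC)c21 | intermediate (not isolated)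
25 | 5-(benzyloxy)-2-[(2R,4R)-7-(benzyloxy)-5,8-dimethoxy-2-phenylchroman-4-yl]-3-methoxyphenol (2,4-trans) | COc1cc(OCc2ccccc2)cc(O)c1[C@H]1C[C@H](c2ccccc2)Oc2c(OC)c(OCc3ccccc3)cc(OC)c21 | intermediate
26 | 6-(benzyloxy)-3-[(2R,4R)-7-(benzyloxy)-5,8-dimethoxy-2-phenylchroman-4-yl]-2-hydroxy-4-methoxybenzaldehyde | COc1cc(OCc2ccccc2)c(C=O)c(O)c1[C@H]1C[C@H](c2ccccc2)Oc2c(OC)c(OCc3ccccc3)cc(OC)c21 | intermediate
27 | (E)-1-{6-(benzyloxy)-3-[(2R,4R)-7-(benzyloxy)-5,8-dimethoxy-2-phenylchroman-4-yl]-2-hydroxy-4-methoxyphenyl}-3-phenylprop-2-en-1-ol (both epimers at the carbinol carbon) | COc1cc(OCc2ccccc2)c(C(O)/C=C/c2ccccc2)c(O)c1[C@H]1C[C@H](c2ccccc2)Oc2c(OC)c(OCc3ccccc3)cc(OC)c21 | intermediate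
28 | (E)-1-{6-(benzyloxy)-3-[(2R,4R)-7-(benzyloxy)-5,8-dimethoxy-2-phenylchroman-4-yl]-2-hydroxy-4-methoxyphenyl}-3-phenylprop-2-en-1-one | COc1cc(OCc2ccccc2)c(C(=O)/C=C/c2ccccc2)c(O)c1[C@H]1C[C@H](c2ccccc2)Oc2c(OC)c(OCc3ccccc3)cc(OC)c21 | intermediate
29 | (E)-1-{2,6-dihydroxy-3-[(2R,4R)-7-hydroxy-5,8-dimethoxy-2-phenylchroman-4-yl]-4-methoxyphenyl}-3-phenylprop-2-en-1-one | COc1cc(O)c(C(=O)/C=C/c2ccccc2)c(O)c1[C@H]1C[C@H](c2ccccc2)Oc2c(OC)c(O)cc(OC)c21 | target

**Step count**
Total: 16 steps. Longest linear sequence: 14 steps (steps 1–8, 10, 12–16, from 5-methoxyresorcinol).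

**Steps most likely to fail**

Step 10. The Lewis acid may hydrate or oligomerise the ynol ether before or after it is attached. The cation may lose a proton to give a flav-3-ene, or be arylated by ring A of a second molecule. Facial selectivity may be too low. Fallback, setting out from 14: the cation is captured with bis(trimethylsilyl)acetylene and BF3·OEt2, an acid-stable alkynylsilane that reacts by the same ipso substitution, to give the trans 4-[(trimethylsilyl)ethynyl]flavan F1. K2CO3 in MeOH gives the terminal alkyne F2. Deprotonation with LiN(SiMe3)2, oxidation of the lithium acetylide with t-BuOOLi to the ynolate and O-silylation with i-Pr3SiOTf give the siloxyalkyne F3. Benzannulation of F3 with 20 under the conditions of step 12 gives the phenol F4, in which the new hydroxyl sits at C4' and the siloxy group at C2'. MeI and K2CO3 give the methyl ether F5, and Bu4NF buffered with AcOH removes the silyl group, which rejoins the route at 25.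

Step 12. Dimerisation or polymerisation of the alkoxyvinylketene may outrun its cycloaddition with the hindered alkyne, the ynol ether may degrade on heating, or the phenol may be consumed by acylation. Fallback, setting out from 14 and 1: ring A' is attached ready-made. Mono-benzylation of 1 (BnBr 1 equiv, K2CO3, DMF) gives 3-(benzyloxy)-5-methoxyphenol F6. Acid-catalysed Friedel–Crafts alkylation of F6 by the flavan-4-yl cation from 14 (catalytic TsOH or BF3·OEt2, CH2Cl2, low temperature) joins C4 to the ring carbon between hydroxyl and methoxyl and arrives at 25 directly. The 2,4-trans product is expected by the same facial bias, and regioisomers from attack at the two other ring positions would have to be separated.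

Step 16. The Lewis acid may open the benzylic C2–O1 ether or ionise C4 with loss of configuration, it may demethylate at C8, and the liberated 2',6'-dihydroxychalcone may cyclise to a flavanone on work-up. Fallback, setting out from 26: the benzyl groups are removed before the enone exists. MeMgBr adds to the aldehyde to give the 1-arylethanol F7, and MnO2 oxidises it to the acetophenone F8. Hydrogenolysis (H2, Pd/C, EtOAc) removes both benzyl groups to give the trihydroxy acetophenone F9. Claisen–Schmidt condensation of F9 with benzaldehyde (KOH, EtOH/H2O, rt) builds the chalcone and arrives at 29 without any Lewis acid.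

**Further compounds**
F1 | step 10 | (2R,4S)-7-(benzyloxy)-5,8-dimethoxy-2-phenyl-4-[(trimethylsilyl)ethynyl]chromane (2,4-trans) | C[Si](C)(C)C#C[C@H]1C[C@H](c2ccccc2)Oc2c(OC)c(OCc3ccccc3)cc(OC)c21
F2 | step 10 | (2R,4R)-7-(benzyloxy)-4-ethynyl-5,8-dimethoxy-2-phenylchromane (2,4-trans) | C#C[C@H]1C[C@H](c2ccccc2)Oc2c(OC)c(OCc3ccccc3)cc(OC)c21
F3 | step 10 | (2R,4R)-7-(benzyloxy)-5,8-dimethoxy-2-phenyl-4-({[tri(propan-2-yl)silyl]oxy}ethynyl)chromane (2,4-trans) | CC(C)[Si](OC#C[C@H]1C[C@H](c2ccccc2)Oc2c(OC)c(OCc3ccccc3)cc(OC)c21)(C(C)C)C(C)C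
F4 | step 10 | 5-(benzyloxy)-2-[(2R,4S)-7-(benzyloxy)-5,8-dimethoxy-2-phenylchroman-4-yl]-3-{[tri(propan-2-yl)silyl]oxy}phenol (2,4-trans) | CC(C)[Si](Oc1cc(OCc2ccccc2)cc(O)c1[C@H]1C[C@H](c2ccccc2)Oc2c(OC)c(OCc3ccccc3)cc(OC)c21)(C(C)C)C(C)C
F5 | step 10 | {5-(benzyloxy)-2-[(2R,4S)-7-(benzyloxy)-5,8-dimethoxy-2-phenylchroman-4-yl]-3-methoxyphenoxy}tri(propan-2-yl)silane (2,4-trans) | CC(C)[Si](Oc1cc(OCc2ccccc2)cc(OC)c1[C@H]1C[C@H](c2ccccc2)Oc2c(OC)c(OCc3ccccc3)cc(OC)c21)(C(C)C)C(C)C
F6 | step 12 | 3-(benzyloxy)-5-methoxyphenol | COc1cc(O)cc(OCc2ccccc2)c1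
F7 | step 16 | 1-{6-(benzyloxy)-3-[(2R,4R)-7-(benzyloxy)-5,8-dimethoxy-2-phenylchroman-4-yl]-2-hydroxy-4-methoxyphenyl}ethan-1-ol (both epimers at the carbinol carbon) | COc1cc(OCc2ccccc2)c(C(C)O)c(O)c1[C@H]1C[C@H](c2ccccc2)Oc2c(OC)c(OCc3ccccc3)cc(OC)c21
F8 | step 16 | 1-{6-(benzyloxy)-3-[(2R,4R)-7-(benzyloxy)-5,8-dimethoxy-2-phenylchroman-4-yl]-2-hydroxy-4-methoxyphenyl}ethan-1-one | COc1cc(OCc2ccccc2)c(C(C)=O)c(O)c1[C@H]1C[C@H](c2ccccc2)Oc2c(OC)c(OCc3ccccc3)cc(OC)c21
F9 | step 16 | 1-{2,6-dihydroxy-3-[(2R,4R)-7-hydroxy-5,8-dimethoxy-2-phenylchroman-4-yl]-4-methoxyphenyl}ethan-1-one | COc1cc(O)c(C(C)=O)c(O)c1[C@H]1C[C@H](c2ccccc2)Oc2c(OC)c(O)cc(OC)c21
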